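**Plan**
1. Locants: chain C1–C7 as in hept-2-enoate (C4 bears OAc, C6 bears the ring); ring C1'–C6' (C1' on C6, C2'=C3', C4' the methyl carbinol).
2. Cuts, last-made first: ring alkene C2'=C3' (ring-closing metathesis), C2=C3 (Wittig), C4–O (aminoxylation), C5–C4 (cyanomethylation), C6–C1' ([3,3]), C1'=C2' of the open chain (Wittig), leaving (R)-linalool.
3. Forward: linalool supplies C3'–C6', C1', the C4' methyl and hydroxyl; the chain is built linearly (enone, allylic propanoate, Ireland–Claisen, two-carbon homologation, aminoxylation/Wittig, acetate) and the only ring closes in the last step.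
4. Stereochemistry: C4' from (R)-linalool; a sacrificial (S)-methyl carbinol (CBS reduction) is relayed by the chair Ireland–Claisen rearrangement of the Z(O)-enolate to C1' and C6; C4 from D-proline; the (E)-enoate from a stabilized ylide.
5. Enabling feature: C2'=C3' is the only disubstituted alkene and sits in the six-membered ring between methine C1' and quaternary carbinol C4', so the open form is a 3-hydroxy-3-methylocta-1,7-diene whose carbinol half is the head of linalool.
6. Helpers: the triethylsilyl ether (on in step 1, off in step 15) and the CH–CH3 end of the sacrificial carbinol, which becomes the (E)-propenyl terminus and leaves as propene in the key step.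

Key step: step 16

Remark: 5-iodo-2-methylpent-2-ene (16) is taken as a purchased reagent; it is otherwise one halide exchange from the commercial bromide.

Step 1
Reactants: 1 (R)-linalool
Product: 2 triethyl{[(3R)-3,7-dimethylocta-1,6-dien-3-yl]oxy}silane
Conditions: Et3SiOTf, 2,6-lutidine, CH2Cl2, −78 → 0 °C
Reagents that add atoms: triethylsilyl trifluoromethanesulfonate, CC[Si](CC)(CC)OS(=O)(=O)C(F)(F)F
Why: Silyl ether protection of the hindered tertiary allylic alcohol with the silyl triflate masks the hydroxyl that would otherwise add in oxa-Michael fashion to the enone of step 3, and the linalool stereocentre (the future C4') is untouched.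

Step 2
Reactants: 2 triethyl{[(3R)-3,7-dimethylocta-1,6-dien-3-yl]oxy}silane
Product: 3 (4R)-4-methyl-4-[(triethylsilyl)oxy]hex-5-enal
Conditions: O3 (1 equiv), CH2Cl2/MeOH, −78 °C, Sudan Red 7B end point; then Me2S, −78 °C → rt
Reagents that add atoms: ozone, O=[O+][O-]
Why: In this ozonolysis the electron-rich trisubstituted alkene should react far faster than the vinyl group, which is monosubstituted and deactivated by the allylic silyloxy group, so that reductive work-up gives the aldehyde whose carbonyl carbon is the future C1'.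

Step 3
Reactants: 3 (4R)-4-methyl-4-[(triethylsilyl)oxy]hex-5-enal; 4 1-(triphenylphosphoranylidene)propan-2-one
Product: 5 (3E,7R)-7-methyl-7-[(triethylsilyl)oxy]nona-3,8-dien-2-one
Conditions: toluene, 90 °C
Reagents that add atoms: none
Why: Wittig olefination with the stabilized acetonyl ylide should give the (E)-enone and installs C2' together with the sacrificial acetyl group.

Step 4
Reactants: 5 (3E,7R)-7-methyl-7-[(triethylsilyl)oxy]nona-3,8-dien-2-one
Product: 6 (2S,3E,7R)-7-methyl-7-[(triethylsilyl)oxy]nona-3,8-dien-2-ol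
Conditions: (R)-2-methyl-CBS-oxazaborolidine (0.2 equiv), catecholborane, toluene, −78 °C; then MeOH, aq. NaOH
Reagents that add atoms: none
Why: In this Corey–Bakshi–Shibata reduction the (R)-oxazaborolidine binds the ketone with the alkenyl group as the large substituent and should deliver hydride to the face that gives the (S)-carbinol, while catecholborane at −78 °C does not hydroborate the alkenes.

Step 5
Reactants: 6 (2S,3E,7R)-7-methyl-7-[(triethylsilyl)oxy]nona-3,8-dien-2-ol
Product: 7 (2S,3E,7R)-7-methyl-7-[(triethylsilyl)oxy]nona-3,8-dien-2-yl propanoate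
Conditions: (EtCO)2O, Et3N, DMAP (cat.), CH2Cl2, 0 °C → rt
Reagents that add atoms: propanoic anhydride, CCC(=O)OC(=O)CC
Why: DMAP-catalysed acylation of the secondary allylic alcohol is a routine esterification that does not touch the carbinol configuration and brings in C5, C6 and C7.

Step 6
Reactants: 7 (2S,3E,7R)-7-methyl-7-[(triethylsilyl)oxy]nona-3,8-dien-2-yl propanoate
Product: 10 (2S,3R,6R)-2,6-dimethyl-3-[(1E)-prop-1-en-1-yl]-6-[(triethylsilyl)oxy]oct-7-enoic acid, via silyl ketene acetal 8 (not isolated), via trimethylsilyl ester 9 (not isolated)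
Conditions: LiN(i-Pr)2, THF/DMPU (4:1), −78 °C; Me3SiCl/Et3N, −78 °C → rt, then 40 °C; aq. NH4Cl
Reagents that add atoms: chlorotrimethylsilane, C[Si](C)(C)Cl (its silyl group is carried only by 8 and 9)
Why: In this Ireland–Claisen rearrangement the polar cosolvent should favour the Z(O)-enolate, whose (Z)-silyl ketene acetal rearranges through a chair with the carbinol methyl equatorial, so that the (S)-C–O centre is transferred suprafacially to C1', the enolate geometry sets C6 in the syn relation, and the new alkene appears as the (E)-propenyl group.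

Step 7
Reactants: 10 (2S,3R,6R)-2,6-dimethyl-3-[(1E)-prop-1-en-1-yl]-6-[(triethylsilyl)oxy]oct-7-enoic acid
Product: 11 (2S,3R,6R)-2,6-dimethyl-3-[(1E)-prop-1-en-1-yl]-6-[(triethylsilyl)oxy]oct-7-en-1-ol
Conditions: LiAlH4, Et2O, 0 °C → rt; aq. NaOH work-up
Reagents that add atoms: none
Why: Hydride reduction with LiAlH4 converts the carboxylic acid into the primary alcohol and leaves the isolated alkenes and the silyl ether alone.

Step 8
Reactants: 11 (2S,3R,6R)-2,6-dimethyl-3-[(1E)-prop-1-en-1-yl]-6-[(triethylsilyl)oxy]oct-7-en-1-ol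
Product: 12 triethyl{[(3R,6R,7S)-8-iodo-3,7-dimethyl-6-[(1E)-prop-1-en-1-yl]oct-1-en-3-yl]oxy}silane
Conditions: I2, PPh3, imidazole, CH2Cl2, 0 °C → rt
Reagents that add atoms: iodine, [I][I]
Why: Appel-type iodination replaces the primary hydroxyl by SN2 displacement of the oxyphosphonium ion under buffered conditions that spare the silyl ether.

Step 9
Reactants: 12 triethyl{[(3R,6R,7S)-8-iodo-3,7-dimethyl-6-[(1E)-prop-1-en-1-yl]oct-1-en-3-yl]oxy}silane
Product: 13 (4R,5S,8R)-4,8-dimethyl-5-[(1E)-prop-1-en-1-yl]-8-[(triethylsilyl)oxy]dec-9-enenitrile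
Conditions: MeCN, n-BuLi, THF, −78 °C; then 12, DMPU, −78 → 0 °C
Reagents that add atoms: acetonitrile (as its lithio derivative), CC#N
Why: SN2 alkylation of lithiated acetonitrile by the primary iodide adds C4 and C3 in one operation, the small carbanion and the polar cosolvent favouring substitution over elimination.

Step 10
Reactants: 13 (4R,5S,8R)-4,8-dimethyl-5-[(1E)-prop-1-en-1-yl]-8-[(triethylsilyl)oxy]dec-9-enenitrile
Product: 14 (4R,5S,8R)-4,8-dimethyl-5-[(1E)-prop-1-en-1-yl]-8-[(triethylsilyl)oxy]dec-9-enal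
Conditions: i-Bu2AlH, CH2Cl2, −78 °C; then aq. potassium sodium tartrate
Reagents that add atoms: water, O
Why: Partial reduction of the nitrile by i-Bu2AlH stops at the N-aluminoimine, which hydrolyses to the aldehyde on work-up, and no stereocentre lies next to the new carbonyl.

Step 11
Reactants: 15 methyl (triphenylphosphoranylidene)acetate; 16 5-iodo-2-methylpent-2-ene
Product: 18 methyl 6-methyl-2-(triphenylphosphoranylidene)hept-5-enoate, via phosphonium iodide 17 (not isolated)
Conditions: MeCN, reflux; then 1 M aq. NaOH, CH2Cl2, rt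
Reagents that add atoms: none
Why: C-alkylation of the stabilized ylide by the primary iodide gives the phosphonium salt, which aqueous NaOH deprotonates to the α-substituted stabilized ylide.

Step 12
Reactants: 14 (4R,5S,8R)-4,8-dimethyl-5-[(1E)-prop-1-en-1-yl]-8-[(triethylsilyl)oxy]dec-9-enal; 18 methyl 6-methyl-2-(triphenylphosphoranylidene)hept-5-enoate
Product: 20 methyl (2E,4S,6R,7S,10R)-6,10-dimethyl-2-(4-methylpent-3-en-1-yl)-4-[(phenylamino)oxy]-7-[(1E)-prop-1-en-1-yl]-10-[(triethylsilyl)oxy]dodeca-2,11-dienoate, via alpha-aminoxy aldehyde 19 (not isolated)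
Conditions: D-proline (0.3 equiv), PhNO (1.0 equiv, slow addition), DMSO, rt; then 18 (1.5 equiv), CH2Cl2, 0 °C → rt
Reagents that add atoms: nitrosobenzene, O=Nc1ccccc1
Why: In this proline-catalysed α-aminoxylation the enamine of D-proline attacks the nitroso oxygen on the face directed by the carboxylic acid and should set (S)-C4 under catalyst control, and the in situ Wittig reaction of the disubstituted stabilized ylide should give the (E)-enoate before the sensitive aldehyde epimerizes.

Step 13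
Reactants: 20 methyl (2E,4S,6R,7S,10R)-6,10-dimethyl-2-(4-methylpent-3-en-1-yl)-4-[(phenylamino)oxy]-7-[(1E)-prop-1-en-1-yl]-10-[(triethylsilyl)oxy]dodeca-2,11-dienoate
Product: 21 methyl (2E,4S,6R,7S,10R)-4-hydroxy-6,10-dimethyl-2-(4-methylpent-3-en-1-yl)-7-[(1E)-prop-1-en-1-yl]-10-[(triethylsilyl)oxy]dodeca-2,11-dienoate
Conditions: Cu(OAc)2 (0.3 equiv), EtOH, rt
Reagents that add atoms: none
Why: Copper-catalysed scission of the weak N–O bond of the O-alkyl-N-arylhydroxylamine frees the allylic alcohol under neutral conditions, and the (E)-geometry holds the hydroxyl away from the ester so that no butenolide can form.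

Step 14
Reactants: 21 methyl (2E,4S,6R,7S,10R)-4-hydroxy-6,10-dimethyl-2-(4-methylpent-3-en-1-yl)-7-[(1E)-prop-1-en-1-yl]-10-[(triethylsilyl)oxy]dodeca-2,11-dienoate
Product: 22 methyl (2E,4S,6R,7S,10R)-4-(acetyloxy)-6,10-dimethyl-2-(4-methylpent-3-en-1-yl)-7-[(1E)-prop-1-en-1-yl]-10-[(triethylsilyl)oxy]dodeca-2,11-dienoate
Conditions: Ac2O, pyridine, DMAP (cat.), CH2Cl2, 0 °C → rt
Reagents that add atoms: acetic anhydride, CC(=O)OC(C)=O
Why: DMAP-catalysed acetylation of the secondary allylic alcohol meets no competition because the tertiary hydroxyl is still silylated.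

Step 15
Reactants: 22 methyl (2E,4S,6R,7S,10R)-4-(acetyloxy)-6,10-dimethyl-2-(4-methylpent-3-en-1-yl)-7-[(1E)-prop-1-en-1-yl]-10-[(triethylsilyl)oxy]dodeca-2,11-dienoate
Product: 23 methyl (2E,4S,6R,7S,10R)-4-(acetyloxy)-10-hydroxy-6,10-dimethyl-2-(4-methylpent-3-en-1-yl)-7-[(1E)-prop-1-en-1-yl]dodeca-2,11-dienoate
Conditions: HF·pyridine, pyridine, THF, 0 °C → rt
Reagents that add atoms: none
Why: Fluoride-mediated desilylation under pyridine buffering removes the triethylsilyl group without ionizing the tertiary allylic alcohol or cleaving the acetate, and the freed hydroxyl assists the metathesis that follows.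

Step 16
Reactants: 23 methyl (2E,4S,6R,7S,10R)-4-(acetyloxy)-10-hydroxy-6,10-dimethyl-2-(4-methylpent-3-en-1-yl)-7-[(1E)-prop-1-en-1-yl]dodeca-2,11-dienoate
Product: 24 methyl (2E,4S,6R)-4-(acetyloxy)-6-[(1S,4R)-4-hydroxy-4-methylcyclohex-2-en-1-yl]-2-(4-methylpent-3-en-1-yl)hept-2-enoate
Conditions: second-generation Grubbs catalyst (H2IMes)(PCy3)Cl2Ru=CHPh (5 mol%), CH2Cl2 (0.005 M), 40 °C
Reagents that add atoms: none
Why: Ring-closing olefin metathesis: the ruthenium benzylidene is exchanged onto the (E)-propenyl group or the hydroxyl-activated vinyl group, the resulting alkylidene adds to the other alkene in an intramolecular [2+2] step, and cycloreversion of the ruthenacyclobutane forms C2'=C3' and expels propene, whose loss drives the reaction. The closest known reaction type is the ring-closing metathesis of 1,7-dienes bearing a free tertiary allylic alcohol to 1-methylcyclohex-2-en-1-ols. The one ring closed is the six-membered carbocycle C1'–C6', closed between two sp2 carbons through the metallacyclobutane, and the ring size allows only the cis alkene. No stereocentre is created: C1' and C4' were fixed by the Ireland–Claisen rearrangement and by linalool, they are not part of the reacting π bonds, and the CH–CH3 unit that carried the chirality is the piece cut off. The step needs chemoselectivity among five alkenes, which the substrate secures because only the vinyl carbinol and the propenyl group are unhindered enough and stand in a 1,7-relationship, whereas the trisubstituted enoate and the isopropylidene alkene are too hindered or electron-poor and could only close large rings; high dilution suppresses intermolecular metathesis.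

**Compound list**
1 | (R)-linalool, (3R)-3,7-dimethylocta-1,6-dien-3-ol | C=C[C@](C)(O)CCC=C(C)C | starting material
2 | triethyl{[(3R)-3,7-dimethylocta-1,6-dien-3-yl]oxy}silane | C=C[C@](C)(O[Si](CC)(CC)CC)CCC=C(C)C | intermediate
3 | (4R)-4-methyl-4-[(triethylsilyl)oxy]hex-5-enal | O=CCC[C@@](C)(O[Si](CC)(CC)CC)C=C | intermediate
4 | 1-(triphenylphosphoranylidene)propan-2-one | CC(=O)C=P(c1ccccc1)(c1ccccc1)c1ccccc1 | starting material
5 | (3E,7R)-7-methyl-7-[(triethylsilyl)oxy]nona-3,8-dien-2-one | CC(=O)/C=C/CC[C@@](C)(O[Si](CC)(CC)CC)C=C | intermediate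
6 | (2S,3E,7R)-7-methyl-7-[(triethylsilyl)oxy]nona-3,8-dien-2-ol | C[C@H](O)/C=C/CC[C@@](C)(O[Si](CC)(CC)CC)C=C | intermediate
7 | (2S,3E,7R)-7-methyl-7-[(triethylsilyl)oxy]nona-3,8-dien-2-yl propanoate | C[C@H](OC(=O)CC)/C=C/CC[C@@](C)(O[Si](CC)(CC)CC)C=C | intermediate
8 | (Z)-O-trimethylsilyl ketene acetal of 7 (methyl cis to OSiMe3; not isolated) | C/C=C(\O[Si](C)(C)C)O[C@@H](C)/C=C/CC[C@@](C)(O[Si](CC)(CC)CC)C=C | intermediate
9 | trimethylsilyl (2S,3R,6R)-2,6-dimethyl-3-[(1E)-prop-1-en-1-yl]-6-[(triethylsilyl)oxy]oct-7-enoate (not isolated) | C[Si](C)(C)OC(=O)[C@@H](C)[C@@H](/C=C/C)CC[C@@](C)(O[Si](CC)(CC)CC)C=C | intermediate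
10 | (2S,3R,6R)-2,6-dimethyl-3-[(1E)-prop-1-en-1-yl]-6-[(triethylsilyl)oxy]oct-7-enoic acid | OC(=O)[C@@H](C)[C@@H](/C=C/C)CC[C@@](C)(O[Si](CC)(CC)CC)C=C | intermediate
11 | (2S,3R,6R)-2,6-dimethyl-3-[(1E)-prop-1-en-1-yl]-6-[(triethylsilyl)oxy]oct-7-en-1-ol | OC[C@@H](C)[C@@H](/C=C/C)CC[C@@](C)(O[Si](CC)(CC)CC)C=C | intermediate
12 | triethyl{[(3R,6R,7S)-8-iodo-3,7-dimethyl-6-[(1E)-prop-1-en-1-yl]oct-1-en-3-yl]oxy}silane | IC[C@@H](C)[C@@H](/C=C/C)CC[C@@](C)(O[Si](CC)(CC)CC)C=C | intermediate
13 | (4R,5S,8R)-4,8-dimethyl-5-[(1E)-prop-1-en-1-yl]-8-[(triethylsilyl)oxy]dec-9-enenitrile | N#CCC[C@@H](C)[C@@H](/C=C/C)CC[C@@](C)(O[Si](CC)(CC)CC)C=C | intermediate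
14 | (4R,5S,8R)-4,8-dimethyl-5-[(1E)-prop-1-en-1-yl]-8-[(triethylsilyl)oxy]dec-9-enal | O=CCC[C@@H](C)[C@@H](/C=C/C)CC[C@@](C)(O[Si](CC)(CC)CC)C=C | intermediate
15 | methyl (triphenylphosphoranylidene)acetate | COC(=O)C=P(c1ccccc1)(c1ccccc1)c1ccccc1 | starting material
16 | 5-iodo-2-methylpent-2-ene | CC(C)=CCCI | starting material
17 | (1-methoxy-6-methyl-1-oxohept-5-en-2-yl)triphenylphosphonium iodide (not isolated) | COC(=O)C(CCC=C(C)C)[P+](c1ccccc1)(c1ccccc1)c1ccccc1.[I-] | intermediate
18 | methyl 6-methyl-2-(triphenylphosphoranylidene)hept-5-enoate | COC(=O)C(CCC=C(C)C)=P(c1ccccc1)(c1ccccc1)c1ccccc1 | intermediate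
19 | (2S,4R,5S,8R)-4,8-dimethyl-2-[(phenylamino)oxy]-5-[(1E)-prop-1-en-1-yl]-8-[(triethylsilyl)oxy]dec-9-enal (not isolated) | O=C[C@H](C[C@@H](C)[C@@H](/C=C/C)CC[C@@](C)(O[Si](CC)(CC)CC)C=C)ONc1ccccc1 | intermediate
20 | methyl (2E,4S,6R,7S,10R)-6,10-dimethyl-2-(4-methylpent-3-en-1-yl)-4-[(phenylamino)oxy]-7-[(1E)-prop-1-en-1-yl]-10-[(triethylsilyl)oxy]dodeca-2,11-dienoate | COC(=O)/C(=C/[C@H](C[C@@H](C)[C@@H](/C=C/C)CC[C@@](C)(O[Si](CC)(CC)CC)C=C)ONc1ccccc1)CCC=C(C)C | intermediate
21 | methyl (2E,4S,6R,7S,10R)-4-hydroxy-6,10-dimethyl-2-(4-methylpent-3-en-1-yl)-7-[(1E)-prop-1-en-1-yl]-10-[(triethylsilyl)oxy]dodeca-2,11-dienoate | COC(=O)/C(=C/[C@H](C[C@@H](C)[C@@H](/C=C/C)CC[C@@](C)(O[Si](CC)(CC)CC)C=C)O)CCC=C(C)C | intermediate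
22 | methyl (2E,4S,6R,7S,10R)-4-(acetyloxy)-6,10-dimethyl-2-(4-methylpent-3-en-1-yl)-7-[(1E)-prop-1-en-1-yl]-10-[(triethylsilyl)oxy]dodeca-2,11-dienoate | COC(=O)/C(=C/[C@H](C[C@@H](C)[C@@H](/C=C/C)CC[C@@](C)(O[Si](CC)(CC)CC)C=C)OC(C)=O)CCC=C(C)C | intermediate
23 | methyl (2E,4S,6R,7S,10R)-4-(acetyloxy)-10-hydroxy-6,10-dimethyl-2-(4-methylpent-3-en-1-yl)-7-[(1E)-prop-1-en-1-yl]dodeca-2,11-dienoate | COC(=O)/C(=C/[C@H](C[C@@H](C)[C@@H](/C=C/C)CC[C@@](C)(O)C=C)OC(C)=O)CCC=C(C)C | intermediate
24 | methyl (2E,4S,6R)-4-(acetyloxy)-6-[(1S,4R)-4-hydroxy-4-methylcyclohex-2-en-1-yl]-2-(4-methylpent-3-en-1-yl)hept-2-enoate | COC(=O)/C(=C/[C@H](C[C@@H](C)[C@H]1C=C[C@](C)(O)CC1)OC(C)=O)CCC=C(C)C | target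

**Step count**
Total: 16 steps. Longest linear sequence: 15 steps (steps 1–10 and 12–16 from (R)-linalool); step 11 is a one-step side branch.

**Steps most likely to fail, with fallbacks**

Step 12. The α-aminoxy aldehyde may oligomerize or lose configuration at C4 before the hindered disubstituted ylide has reacted, and nitrosobenzene may be consumed by side reactions, so that both conversion and the C4 configuration suffer. The fallback makes the C5–C4 bond by a catalyst-controlled organozinc addition instead; it sets out from 12 and 18 and comes back at 21. Ylide 18 is condensed with 2,2-dimethoxyacetaldehyde (Wittig, CH2Cl2) to the acetal methyl (2E)-2-(2,2-dimethoxyethylidene)-6-methylhept-5-enoate F1, which dilute aqueous acid hydrolyses to the aldehyde methyl (2E)-6-methyl-2-(2-oxoethylidene)hept-5-enoate F2. Iodide 12 is converted by iodine–zinc exchange (Et2Zn, CuI cat., 50 °C) into the dialkylzinc bis{(2S,3R,6R)-2,6-dimethyl-3-[(1E)-prop-1-en-1-yl]-6-[(triethylsilyl)oxy]oct-7-en-1-yl}zinc F3. F3 is added to F2 with Ti(Oi-Pr)4 and (1R,2R)-1,2-bis(trifluoromethanesulfonamido)cyclohexane (toluene, −20 °C); the ligand should fix (S)-C4 and the product is 21.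

Step 6. Incomplete control of enolate geometry would erode the syn relation between C6 and C1'. The fallback separates the two centres; it sets out from 6 and comes back at 11. Johnson–Claisen rearrangement of 6 (triethyl orthoacetate, EtCO2H cat., 140 °C) sets C1' alone by the same chair chirality transfer and gives the ester ethyl (3S,6R)-6-methyl-3-[(1E)-prop-1-en-1-yl]-6-[(triethylsilyl)oxy]oct-7-enoate F4. Saponification (LiOH, THF/H2O) gives the acid (3S,6R)-6-methyl-3-[(1E)-prop-1-en-1-yl]-6-[(triethylsilyl)oxy]oct-7-enoic acid F5. Coupling with (4S)-4-benzyl-1,3-oxazolidin-2-one (dicyclohexylcarbodiimide, DMAP) gives the imide (4S)-4-benzyl-3-{(3S,6R)-6-methyl-3-[(1E)-prop-1-en-1-yl]-6-[(triethylsilyl)oxy]oct-7-enoyl}-1,3-oxazolidin-2-one F6. Auxiliary-controlled methylation of its sodium enolate (NaN(SiMe3)2, MeI, THF, −78 °C) sets C6 and gives the imide (4S)-4-benzyl-3-{(2S,3R,6R)-2,6-dimethyl-3-[(1E)-prop-1-en-1-yl]-6-[(triethylsilyl)oxy]oct-7-enoyl}-1,3-oxazolidin-2-one F7, which LiBH4 (THF, MeOH) cleaves reductively to 11.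

Step 9. Substitution at the β-branched primary iodide may be slow and elimination by the basic carbanion may compete. The fallback replaces the substitution by olefination and conjugate reduction; it sets out from 11 and comes back at 14. Dess–Martin oxidation of 11 gives the aldehyde (2S,3R,6R)-2,6-dimethyl-3-[(1E)-prop-1-en-1-yl]-6-[(triethylsilyl)oxy]oct-7-enal F8. Wittig reaction with (triphenylphosphoranylidene)acetaldehyde (toluene, 80 °C) gives the enal (2E,4R,5R,8R)-4,8-dimethyl-5-[(1E)-prop-1-en-1-yl]-8-[(triethylsilyl)oxy]deca-2,9-dienal F9, and conjugate reduction with [(Ph3P)CuH]6 (toluene, rt) gives 14.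

**Further compounds**
F1 | step 12 | methyl (2E)-2-(2,2-dimethoxyethylidene)-6-methylhept-5-enoate | COC(=O)/C(=C/C(OC)OC)CCC=C(C)C
F2 | step 12 | methyl (2E)-6-methyl-2-(2-oxoethylidene)hept-5-enoate | COC(=O)/C(=C/C=O)CCC=C(C)C
F3 | step 12 | bis{(2S,3R,6R)-2,6-dimethyl-3-[(1E)-prop-1-en-1-yl]-6-[(triethylsilyl)oxy]oct-7-en-1-yl}zinc | [Zn](C[C@@H](C)[C@@H](/C=C/C)CC[C@@](C)(O[Si](CC)(CC)CC)C=C)C[C@@H](C)[C@@H](/C=C/C)CC[C@@](C)(O[Si](CC)(CC)CC)C=C
F4 | step 6 | ethyl (3S,6R)-6-methyl-3-[(1E)-prop-1-en-1-yl]-6-[(triethylsilyl)oxy]oct-7-enoate | CCOC(=O)C[C@@H](/C=C/C)CC[C@@](C)(O[Si](CC)(CC)CC)C=C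
F5 | step 6 | (3S,6R)-6-methyl-3-[(1E)-prop-1-en-1-yl]-6-[(triethylsilyl)oxy]oct-7-enoic acid | OC(=O)C[C@@H](/C=C/C)CC[C@@](C)(O[Si](CC)(CC)CC)C=C
F6 | step 6 | (4S)-4-benzyl-3-{(3S,6R)-6-methyl-3-[(1E)-prop-1-en-1-yl]-6-[(triethylsilyl)oxy]oct-7-enoyl}-1,3-oxazolidin-2-one | O=C(C[C@@H](/C=C/C)CC[C@@](C)(O[Si](CC)(CC)CC)C=C)N1[C@@H](Cc2ccccc2)COC1=O
F7 | step 6 | (4S)-4-benzyl-3-{(2S,3R,6R)-2,6-dimethyl-3-[(1E)-prop-1-en-1-yl]-6-[(triethylsilyl)oxy]oct-7-enoyl}-1,3-oxazolidin-2-one | O=C([C@@H](C)[C@@H](/C=C/C)CC[C@@](C)(O[Si](CC)(CC)CC)C=C)N1[C@@H](Cc2ccccc2)COC1=O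
F8 | step 9 | (2S,3R,6R)-2,6-dimethyl-3-[(1E)-prop-1-en-1-yl]-6-[(triethylsilyl)oxy]oct-7-enal | O=C[C@@H](C)[C@@H](/C=C/C)CC[C@@](C)(O[Si](CC)(CC)CC)C=C
F9 | step 9 | (2E,4R,5R,8R)-4,8-dimethyl-5-[(1E)-prop-1-en-1-yl]-8-[(triethylsilyl)oxy]deca-2,9-dienal | O=C/C=C/[C@@H](C)[C@@H](/C=C/C)CC[C@@](C)(O[Si](CC)(CC)CC)C=C
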